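**Plan**
- Retrosynthetic cuts, in order: the O–S bond of the C3 sulfate; the O-benzyl bonds on O5 and O3'; C5–O (back to C5–F); O1–C8a of the pyranone ring C; C3–C4 (ketone enolate plus aroyl chloride).
- Enabling feature: O1–C8a and C5–O both lie ortho to C4a, the ring-A carbon that carries the C4 carbonyl. A 2,6-difluoro-4-methoxybenzoyl unit therefore offers two equivalent, carbonyl-activated C–F bonds, one for ring closure and one for the C5 oxygen.
- Forward: the ring-B acetophenone becomes its α-(methoxymethoxy) ketone and is C-acylated (C3–C4). Enolate O-arylation then closes ring C, the only ring made (rings A and B are bought). Benzyl oxide replaces the C5 fluoride, the MOM group is removed, O3 is sulfated and the benzyl groups are removed last.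
- Stereochemistry: the target has no stereocentre, axis or configurational double bond, so nothing has to be set. The one stereocentre on the way (central carbon of the diketone, racemic and enolisable) becomes sp2 C3 on ring closure.

Key step: step 7

Remark: the target is achiral, so "single enantiomer" needs no action; because it is drawn as the free sulfuric acid monoester, the sulfate is carried as its triethylammonium salt and the cation is exchanged for a proton only in the last operation (cold resin, immediate freeze-drying), since flavonol sulfates hydrolyse slowly once acidic.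

**Route**

Step 1
Reactants: 1 3'-hydroxy-4'-methoxyacetophenone
Product: 2 1-[3-(benzyloxy)-4-methoxyphenyl]ethan-1-one
Conditions: BnBr, K2CO3, DMF, 60 °C
Reagents that add atoms: benzyl bromide, BrCc1ccccc1
Why: Williamson etherification of the only phenol masks 3'-OH as a benzyl ether that should survive the basic and acidic steps ahead and fall by hydrogenolysis at the end.

Step 2
Reactants: 2 1-[3-(benzyloxy)-4-methoxyphenyl]ethan-1-one
Product: 3 2-bromo-1-[3-(benzyloxy)-4-methoxyphenyl]ethan-1-one
Conditions: CuBr2 (2.1 equiv), EtOAc–CHCl3, reflux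
Reagents that add atoms: copper(II) bromide, Br[Cu]Br
Why: Copper(II) bromide α-bromination of an aryl methyl ketone (King–Ostrum conditions) should monobrominate the methyl group through the enol and spare the electron-rich ring and the benzyl ether.

Step 3
Reactants: 3 2-bromo-1-[3-(benzyloxy)-4-methoxyphenyl]ethan-1-one
Product: 5 1-[3-(benzyloxy)-4-methoxyphenyl]-2-hydroxyethan-1-one, via formate ester 4 (not isolated)
Conditions: HCO2Na (3 equiv), EtOH–H2O, reflux
Reagents that add atoms: sodium formate, [Na+].[O-]C=O
Why: SN2 displacement of the phenacyl bromide by formate and hydrolysis of the formate ester in the same pot is the standard way from an α-bromo ketone to the α-hydroxy ketone without the side reactions of free hydroxide.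

Step 4
Reactants: 5 1-[3-(benzyloxy)-4-methoxyphenyl]-2-hydroxyethan-1-one
Product: 6 1-[3-(benzyloxy)-4-methoxyphenyl]-2-(methoxymethoxy)ethan-1-one
Conditions: MOMCl, i-Pr2NEt, CH2Cl2, 0 °C to rt
Reagents that add atoms: chloromethyl methyl ether, COCCl
Why: O-alkylation of the primary alcohol gives a methoxymethyl acetal that tolerates amide base, carbonate and alkoxide and can later be removed by acid while the benzyl ethers stay.

Step 5
Reactants: 7 2,6-difluoro-4-methoxybenzoic acid
Product: 8 2,6-difluoro-4-methoxybenzoyl chloride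
Conditions: (COCl)2, cat. DMF, CH2Cl2, 0 °C to rt; evaporate, use crude
Reagents that add atoms: oxalyl chloride, O=C(Cl)C(=O)Cl
Why: Vilsmeier-catalysed acid chloride formation gives only gaseous by-products, so the acid chloride can be used directly after evaporation.

Step 6
Reactants: 6 1-[3-(benzyloxy)-4-methoxyphenyl]-2-(methoxymethoxy)ethan-1-one; 8 2,6-difluoro-4-methoxybenzoyl chloride
Product: 10 1-[3-(benzyloxy)-4-methoxyphenyl]-3-(2,6-difluoro-4-methoxyphenyl)-2-(methoxymethoxy)propane-1,3-dione (racemic; keto–enol mixture), via lithium enolate 9 (not isolated)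
Conditions: LiHMDS (2.2 equiv), THF, −78 °C; then 8 (1.2 equiv), −78 to 0 °C; aq. NH4Cl
Reagents that add atoms: lithium bis(trimethylsilyl)amide, [Li]N([Si](C)(C)C)[Si](C)(C)C (supplies the lithium of 9 only)
Why: Claisen-type C-acylation of a preformed lithium enolate with an aroyl chloride, as used for flavone diketones, should go through carbon because lithium is chelated between the enolate and MOM oxygens in THF, and the second equivalent of base takes up the acidic diketone proton so that 9 is not spent as a base.

Step 7
Reactants: 10 1-[3-(benzyloxy)-4-methoxyphenyl]-3-(2,6-difluoro-4-methoxyphenyl)-2-(methoxymethoxy)propane-1,3-dione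
Product: 11 2-[3-(benzyloxy)-4-methoxyphenyl]-5-fluoro-7-methoxy-3-(methoxymethoxy)-4H-chromen-4-one
Conditions: K2CO3 (2 equiv), dry DMF, 60 °C
Reagents that add atoms: none
Why: Carbonate removes the proton of the central CH(OMOM), and the enolate oxygen on the ring-B carbonyl carbon adds to one of the two C–F carbons ortho to the aroyl carbonyl, giving a Meisenheimer anion whose charge at C4a is delocalised into C4=O and which collapses with loss of fluoride (addition–elimination SNAr). The closest known reaction type is the base-mediated cyclisation of 1-(2-haloaryl)-1,3-diketones to chromones and flavones. The pyranone ring closes in a formally 6-endo-trig mode with respect to the C4a=C8a bond, forming O1–C8a. No stereocentre is created, and the racemic centre of 10 becomes the sp2 carbon C3. The step needs O-arylation and a single regioisomer: attack by the central carbon or by the other carbonyl oxygen would each need a four-membered ring, and the two fluorines are equivalent, so only 11 should form. The remaining fluoride sits at C5, ortho to C4a and peri to the C4 oxygen, and should survive carbonate for use in step 8.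

Step 8
Reactants: 11 2-[3-(benzyloxy)-4-methoxyphenyl]-5-fluoro-7-methoxy-3-(methoxymethoxy)-4H-chromen-4-one; 12 benzyl alcohol
Product: 14 5-(benzyloxy)-2-[3-(benzyloxy)-4-methoxyphenyl]-7-methoxy-3-(methoxymethoxy)-4H-chromen-4-one, via sodium benzyl oxide 13 (not isolated)
Conditions: 12 (1.5 equiv), NaH (1.5 equiv), THF, 0 °C; then 11, THF–DMF, 0 to 40 °C
Reagents that add atoms: sodium hydride, [Na+].[H-] (supplies the sodium of 13 only)
Why: Nucleophilic aromatic substitution of a 5-fluorochromone by an alkoxide should work because the fluoride is activated by the ortho C4 carbonyl and not deactivated by the meta-placed O1 and 7-OMe, while the 2-aryl and 3-OMOM groups shield C2 from conjugate addition.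

Step 9
Reactants: 14 5-(benzyloxy)-2-[3-(benzyloxy)-4-methoxyphenyl]-7-methoxy-3-(methoxymethoxy)-4H-chromen-4-one
Product: 15 5-(benzyloxy)-2-[3-(benzyloxy)-4-methoxyphenyl]-3-hydroxy-7-methoxy-4H-chromen-4-one
Conditions: HCl (1.25 M in MeOH), THF, 40 °C
Reagents that add atoms: none
Why: Acid-catalysed acetal exchange with methanol removes the enol MOM ether as dimethoxymethane under conditions too mild to cleave aryl benzyl or methyl ethers.

Step 10
Reactants: 15 5-(benzyloxy)-2-[3-(benzyloxy)-4-methoxyphenyl]-3-hydroxy-7-methoxy-4H-chromen-4-one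
Product: 16 triethylammonium 5-(benzyloxy)-2-[3-(benzyloxy)-4-methoxyphenyl]-7-methoxy-4-oxo-4H-chromen-3-yl sulfate
Conditions: SO3·NEt3 (4 equiv), Et3N (1 equiv), DMF, 50 °C; silica gel (CH2Cl2–MeOH–Et3N)
Reagents that add atoms: sulfur trioxide–triethylamine complex, CC[N+](CC)(CC)S(=O)(=O)[O-]
Why: O-sulfonation with an SO3–amine complex is the usual method for flavonoid sulfates, 3-OH is the only free hydroxyl because O5 and O3' are benzylated, and the amine of the complex stays as the counter-ion so the step has no by-product.

Step 11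
Reactants: 16 triethylammonium 5-(benzyloxy)-2-[3-(benzyloxy)-4-methoxyphenyl]-7-methoxy-4-oxo-4H-chromen-3-yl sulfate
Product: 18 ombuin 3-O-sulfate (5-hydroxy-2-(3-hydroxy-4-methoxyphenyl)-7-methoxy-4-oxo-4H-chromen-3-yl hydrogen sulfate), via triethylammonium salt 17 (not isolated)
Conditions: H2 (1 atm), 10% Pd/C, MeOH–THF, rt; filter; Dowex 50W (H+ form), H2O–MeOH, 0 °C; freeze-dry
Reagents that add atoms: none
Why: Palladium-catalysed hydrogenolysis should cleave both aryl benzyl ethers while the sulfate salt, the aryl methyl ethers and the chromone C2=C3 bond stay intact, and the sulfonic acid resin then exchanges triethylammonium for a proton.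

**Compound list**
1 | 3'-hydroxy-4'-methoxyacetophenone | CC(=O)c1ccc(OC)c(O)c1 | starting material
2 | 1-[3-(benzyloxy)-4-methoxyphenyl]ethan-1-one | CC(=O)c1ccc(OC)c(OCc2ccccc2)c1 | intermediate
3 | 2-bromo-1-[3-(benzyloxy)-4-methoxyphenyl]ethan-1-one | O=C(CBr)c1ccc(OC)c(OCc2ccccc2)c1 | intermediate
4 | 2-[3-(benzyloxy)-4-methoxyphenyl]-2-oxoethyl formate (formed in the flask) | O=COCC(=O)c1ccc(OC)c(OCc2ccccc2)c1 | intermediate
5 | 1-[3-(benzyloxy)-4-methoxyphenyl]-2-hydroxyethan-1-one | O=C(CO)c1ccc(OC)c(OCc2ccccc2)c1 | intermediate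
6 | 1-[3-(benzyloxy)-4-methoxyphenyl]-2-(methoxymethoxy)ethan-1-one | COCOCC(=O)c1ccc(OC)c(OCc2ccccc2)c1 | intermediate
7 | 2,6-difluoro-4-methoxybenzoic acid | COc1cc(F)c(C(=O)O)c(F)c1 | starting material
8 | 2,6-difluoro-4-methoxybenzoyl chloride | COc1cc(F)c(C(=O)Cl)c(F)c1 | intermediate
9 | lithium (Z)-enolate of ketone 6, chelated (formed in the flask) | [Li]O/C(=C\OCOC)c1ccc(OC)c(OCc2ccccc2)c1 | intermediate
10 | 1-[3-(benzyloxy)-4-methoxyphenyl]-3-(2,6-difluoro-4-methoxyphenyl)-2-(methoxymethoxy)propane-1,3-dione (racemic, enolisable) | COCOC(C(=O)c1c(F)cc(OC)cc1F)C(=O)c1ccc(OC)c(OCc2ccccc2)c1 | intermediate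
11 | 2-[3-(benzyloxy)-4-methoxyphenyl]-5-fluoro-7-methoxy-3-(methoxymethoxy)-4H-chromen-4-one | COCOc1c(-c2ccc(OC)c(OCc3ccccc3)c2)oc2cc(OC)cc(F)c2c1=O | intermediate
12 | benzyl alcohol | OCc1ccccc1 | starting material
13 | sodium benzyl oxide (formed in the flask) | [Na+].[O-]Cc1ccccc1 | intermediate
14 | 5-(benzyloxy)-2-[3-(benzyloxy)-4-methoxyphenyl]-7-methoxy-3-(methoxymethoxy)-4H-chromen-4-one | COCOc1c(-c2ccc(OC)c(OCc3ccccc3)c2)oc2cc(OC)cc(OCc3ccccc3)c2c1=O | intermediate
15 | 5-(benzyloxy)-2-[3-(benzyloxy)-4-methoxyphenyl]-3-hydroxy-7-methoxy-4H-chromen-4-one | COc1cc(OCc2ccccc2)c2c(=O)c(O)c(-c3ccc(OC)c(OCc4ccccc4)c3)oc2c1 | intermediate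
16 | triethylammonium 5-(benzyloxy)-2-[3-(benzyloxy)-4-methoxyphenyl]-7-methoxy-4-oxo-4H-chromen-3-yl sulfate | COc1cc(OCc2ccccc2)c2c(=O)c(OS(=O)(=O)[O-])c(-c3ccc(OC)c(OCc4ccccc4)c3)oc2c1.CC[NH+](CC)CC | intermediate
17 | triethylammonium 5-hydroxy-2-(3-hydroxy-4-methoxyphenyl)-7-methoxy-4-oxo-4H-chromen-3-yl sulfate (formed in the flask) | COc1cc(O)c2c(=O)c(OS(=O)(=O)[O-])c(-c3ccc(OC)c(O)c3)oc2c1.CC[NH+](CC)CC | intermediate
18 | ombuin 3-O-sulfate | COc1cc(O)c2c(=O)c(OS(=O)(=O)O)c(-c3ccc(OC)c(O)c3)oc2c1 | target

**Step count**
Total steps: 11. Longest linear sequence: 10 steps (1 to 18 through steps 1–4 and 6–11); step 5 is a one-step side branch.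

**Steps most likely to fail**

Step 6. The enolate may be acylated on oxygen to give an enol ester, the diketone may be acylated a second time, or the excess amide base may consume the acid chloride. The fallback reaches the diketone at a lower oxidation level and sets out from 6. Enolate 9 (from 6 with LDA, THF, −78 °C) is added to purchased 2,6-difluoro-4-methoxybenzaldehyde F1. This should give the aldol 1-[3-(benzyloxy)-4-methoxyphenyl]-3-(2,6-difluoro-4-methoxyphenyl)-3-hydroxy-2-(methoxymethoxy)propan-1-one F2 as a mixture of diastereomers. Dess–Martin periodinane in CH2Cl2 then oxidises the secondary alcohol, which erases the diastereomer issue and returns to the route at 10.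

Step 8. The pyranone carbonyl is only a modest activator, so fluoride displacement may be slow, and benzyl oxide may instead add to C2 and open the pyranone ring. The fallback installs the C5 oxygen before ring closure and sets out from 6 and 12. Purchased 2,6-difluoro-4-methoxybenzaldehyde F1 is treated with one equivalent of 13 in THF at 0 °C. One aldehyde-activated fluoride should be replaced to give 2-(benzyloxy)-6-fluoro-4-methoxybenzaldehyde F3, the new alkoxy group slowing a second substitution. Aldol addition of enolate 9 gives 1-[3-(benzyloxy)-4-methoxyphenyl]-3-[2-(benzyloxy)-6-fluoro-4-methoxyphenyl]-3-hydroxy-2-(methoxymethoxy)propan-1-one F4. Dess–Martin oxidation gives 1-[2-(benzyloxy)-6-fluoro-4-methoxyphenyl]-3-[3-(benzyloxy)-4-methoxyphenyl]-2-(methoxymethoxy)propane-1,3-dione F5. K2CO3 in DMF then closes O1–C8a by the same enolate O-arylation on the one remaining C–F bond and returns to the route at 14.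

Step 11. Debenzylation may stall in the presence of the sulfate salt, especially at the hindered peri 5-O-benzyl ether, or the sulfate ester may be lost by solvolysis during a long hydrogenation. The fallback removes the benzyl groups before sulfation and sets out from 15. Hydrogenolysis (H2, Pd/C, THF–MeOH) gives ombuin (3,5,3'-trihydroxy-7,4'-dimethoxyflavone) F6. Carbodiimide-mediated sulfation with Bu4N·HSO4 and DCC in pyridine at 4 °C should then go to 3-OH, the most acidic free hydroxyl: 5-OH is held in a hydrogen bond to the C4 carbonyl and 3'-OH is the least acidic. This gives tetrabutylammonium ombuin 3-O-sulfate F7. Cold proton exchange on the sulfonic acid resin returns to the route at 18.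

**Further compounds**
F1 | step 6 | 2,6-difluoro-4-methoxybenzaldehyde (purchased) | COc1cc(F)c(C=O)c(F)c1
F2 | step 6 | 1-[3-(benzyloxy)-4-methoxyphenyl]-3-(2,6-difluoro-4-methoxyphenyl)-3-hydroxy-2-(methoxymethoxy)propan-1-one (mixture of diastereomers, racemic) | COCOC(C(O)c1c(F)cc(OC)cc1F)C(=O)c1ccc(OC)c(OCc2ccccc2)c1
F3 | step 8 | 2-(benzyloxy)-6-fluoro-4-methoxybenzaldehyde | COc1cc(F)c(C=O)c(OCc2ccccc2)c1
F4 | step 8 | 1-[3-(benzyloxy)-4-methoxyphenyl]-3-[2-(benzyloxy)-6-fluoro-4-methoxyphenyl]-3-hydroxy-2-(methoxymethoxy)propan-1-one (mixture of diastereomers, racemic) | COCOC(C(O)c1c(F)cc(OC)cc1OCc1ccccc1)C(=O)c1ccc(OC)c(OCc2ccccc2)c1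
F5 | step 8 | 1-[2-(benzyloxy)-6-fluoro-4-methoxyphenyl]-3-[3-(benzyloxy)-4-methoxyphenyl]-2-(methoxymethoxy)propane-1,3-dione (racemic, enolisable) | COCOC(C(=O)c1c(F)cc(OC)cc1OCc1ccccc1)C(=O)c1ccc(OC)c(OCc2ccccc2)c1
F6 | step 11 | ombuin (3,5,3'-trihydroxy-7,4'-dimethoxyflavone) | COc1cc(O)c2c(=O)c(O)c(-c3ccc(OC)c(O)c3)oc2c1
F7 | step 11 | tetrabutylammonium ombuin 3-O-sulfate | COc1cc(O)c2c(=O)c(OS(=O)(=O)[O-])c(-c3ccc(OC)c(O)c3)oc2c1.CCCC[N+](CCCC)(CCCC)CCCC
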